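**Plan**

- Retrosynthesis: the three phenols are unmasked last (O–CH3 cuts). The ring C3=C4 double bond is taken back to C3–H/C4–H. The furanone ring is then opened at O1–C5 and at C2–C3, which excises the O1–C2(=O) unit as carbon dioxide. The remaining 1,3,5-triarylpent-4-yn-1-one is cut at C4–C5 (alkynyl anion plus chalcone), and the chalcone at its C=C bond.
- Enabling feature: in the furanone ring, C3 carries the aroyl group and C5 carries the exocyclic benzylidene carbon C6. Opened up, C3 is the enolisable α-CH2 of an aryl ketone and C5≡C6 is an arylalkyne of the same oxidation level. These two carbons lie 1,3 to each other on either side of the lactone O1–C2(=O) unit, so CO2 can enter as the two-atom partner of a formal (3+2) annulation.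
- Forward order: O-methylation, Claisen–Schmidt condensation, conjugate alkynylation (open chain complete), silver-catalysed carboxylative cyclisation (the only ring construction; lactone ring, 3-aroyl group and 5-benzylidene group arise together), selenoxide dehydrogenation to the butenolide, global demethylation.
- Stereochemistry: the only stereo-element of the target is the Z C5=C6 bond. It comes from anti addition of carboxylate and silver across the alkyne followed by stereoretentive protodemetalation, and it is also the thermodynamic isomer. The sp3 centres at C3 and C4 are transient, racemic and erased in step 5.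

Key step: step 4

**Route**

Step 1
Reactants: 1 1-(3,5-dibromo-4-hydroxyphenyl)ethanone
Product: 2 1-(3,5-dibromo-4-methoxyphenyl)ethanone
Conditions: MeI, K2CO3, acetone, reflux
Reagents that add atoms: iodomethane, CI
Why: Williamson ether synthesis, in which the acidic 2,6-dibromophenol is deprotonated by K2CO3 and O-methylated by SN2 on iodomethane; the mask is needed because a free phenoxide would consume the base and stall the enolate carboxylation of step 4.

Step 2
Reactants: 2 1-(3,5-dibromo-4-methoxyphenyl)ethanone; 3 3,5-dibromo-4-methoxybenzaldehyde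
Product: 4 (E)-1,3-bis(3,5-dibromo-4-methoxyphenyl)prop-2-en-1-one
Conditions: NaOH (aq), EtOH, rt
Reagents that add atoms: none
Why: Claisen–Schmidt condensation (crossed aldol addition, then E1cB loss of water) between the only enolisable partner 2 and the non-enolisable aldehyde 3, which should give the thermodynamically preferred E enone.

Step 3
Reactants: 4 (E)-1,3-bis(3,5-dibromo-4-methoxyphenyl)prop-2-en-1-one; 5 1-ethynyl-4-methoxybenzene
Product: 9 rac-1,3-bis(3,5-dibromo-4-methoxyphenyl)-5-(4-methoxyphenyl)pent-4-yn-1-one, via lithium acetylide 6 (not isolated), via diethylalkynylalane 7 (not isolated), via aluminium enolate 8 (not isolated)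
Conditions: 5, n-BuLi, Et2O–hexane, 0 °C; Et2AlCl, 0 °C to rt; then 4, Et2O–toluene, rt; 1 M HCl, 0 °C
Reagents that add atoms: none
Why: Hooz-type conjugate alkynylation of an enone that can reach the s-cis conformation, in which aluminium binds the carbonyl oxygen and the alkynyl group is passed to the β-carbon through a six-membered cyclic array to give the Z aluminium enolate 8 and, on protonation, ketone 9; the new benzylic centre is racemic and is erased in step 5, and all n-BuLi is consumed by the alkyne before the aryl bromides are introduced.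

Step 4
Reactants: 9 rac-1,3-bis(3,5-dibromo-4-methoxyphenyl)-5-(4-methoxyphenyl)pent-4-yn-1-one
Product: 12 rac-(3S,4S)-3-(3,5-dibromo-4-methoxybenzoyl)-4-(3,5-dibromo-4-methoxyphenyl)-5-[(Z)-(4-methoxyphenyl)methylidene]oxolan-2-one, via guanidinium β-keto carboxylate 10 (not isolated), via vinylsilver lactone 11 (not isolated)
Conditions: AgOCOPh (20 mol %), MTBD (7-methyl-1,5,7-triazabicyclo[4.4.0]dec-5-ene, 4 equiv), CO2 (1.0 MPa), MeCN, 25 °C; then cold 1 M HCl
Reagents that add atoms: carbon dioxide, O=C=O
Why: MTBD reversibly deprotonates the only enolisable position of 9 (the CH2 next to the electron-poor aroyl group) and the enolate carbon adds to CO2 to give the β-keto carboxylate 10 in an uphill, reversible C–C bond formation; monovalent silver then activates the alkyne as a π-complex, the carboxylate oxygen adds anti to silver at the near alkyne carbon to give the vinylsilver lactone 11, and protonation of the C–Ag bond with retention releases 12 and the catalyst, so the irreversible ring closure drains the carboxylation equilibrium. The closest known reaction type is the silver benzoate/MTBD-catalysed cascade carboxylation–cyclisation of alkyne-bearing aryl ketones with CO2 to 3-acyl-5-ylidene γ-lactones, in effect a formal (3+2) annulation of CO2 across the C3–C4–C5 unit. The furanone ring (O1, C2, C3, C4, C5) closes in the 5-exo-dig mode. The Z geometry of C5=C6 follows from the anti oxy-argentation and the stereoretentive protodemetalation; the C3 and C4 centres are formed racemic, C3 is epimerisable through the β-keto lactone enol and should settle trans to the C4 aryl group, and both are erased in step 5. The step needs carboxylate-O rather than enol-O attack on the alkyne (the latter would give a furan without uptake of CO2) and 5-exo rather than 6-endo closure: the CO2 pressure keeps the anionic, more nucleophilic carboxylate available, the basic medium and the three-atom tether favour the exo mode, and the site of carboxylation is fixed because 9 has a single enolisable α-position.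

Step 5
Reactants: 12 rac-(3S,4S)-3-(3,5-dibromo-4-methoxybenzoyl)-4-(3,5-dibromo-4-methoxyphenyl)-5-[(Z)-(4-methoxyphenyl)methylidene]oxolan-2-one
Product: 15 (Z)-3-(3,5-dibromo-4-methoxybenzoyl)-4-(3,5-dibromo-4-methoxyphenyl)-5-[(4-methoxyphenyl)methylidene]furan-2(5H)-one, via C3 phenylselenide 13 (not isolated), via selenoxide 14 (not isolated)
Conditions: PhSeCl, pyridine, CH2Cl2, 0 °C; 1 M HCl wash; then 30 % H2O2, CH2Cl2, 0 °C to rt
Reagents that add atoms: none
Why: Reich-type dehydrogenation of a β-dicarbonyl compound by α-selenenylation and selenoxide syn-elimination, in which the enol of the β-keto lactone is selenenylated at C3 on the face anti to the C4 aryl group, so that selenium sits cis to H-4 (the only β-hydrogen) and the selenoxide should eliminate below room temperature to the C3=C4 bond without touching the Z exocyclic alkene.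

Step 6
Reactants: 15 (Z)-3-(3,5-dibromo-4-methoxybenzoyl)-4-(3,5-dibromo-4-methoxyphenyl)-5-[(4-methoxyphenyl)methylidene]furan-2(5H)-one
Product: 17 cadiolide A, via tris(dibromoboryl) ether 16 (not isolated)
Conditions: BBr3 (excess), CH2Cl2, −78 °C to rt; then H2O, 0 °C
Reagents that add atoms: none
Why: Lewis-acid cleavage of aryl methyl ethers, in which each ether oxygen is borylated and bromide removes the methyl group by SN2 to give the aryloxy-dibromoboranes 16 that are hydrolysed on quench; the enol lactone, the diaryl ketone, the aryl bromides and the thermodynamically preferred Z-benzylidene should survive.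

**Compound list**

1 | 1-(3,5-dibromo-4-hydroxyphenyl)ethanone | CC(=O)c1cc(Br)c(O)c(Br)c1 | starting material
2 | 1-(3,5-dibromo-4-methoxyphenyl)ethanone | CC(=O)c1cc(Br)c(OC)c(Br)c1 | intermediate
3 | 3,5-dibromo-4-methoxybenzaldehyde | O=Cc1cc(Br)c(OC)c(Br)c1 | starting material
4 | (E)-1,3-bis(3,5-dibromo-4-methoxyphenyl)prop-2-en-1-one | O=C(/C=C/c1cc(Br)c(OC)c(Br)c1)c1cc(Br)c(OC)c(Br)c1 | intermediate
5 | 1-ethynyl-4-methoxybenzene | C#Cc1ccc(OC)cc1 | starting material
6 | lithium (4-methoxyphenyl)acetylide | [Li]C#Cc1ccc(OC)cc1 | intermediate (not isolated)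
7 | diethyl[(4-methoxyphenyl)ethynyl]alane | CC[Al](CC)C#Cc1ccc(OC)cc1 | intermediate (not isolated)
8 | diethylaluminium (Z)-1,3-bis(3,5-dibromo-4-methoxyphenyl)-5-(4-methoxyphenyl)pent-1-en-4-yn-1-olate (racemic) | CC[Al](CC)O/C(=C\C(C#Cc1ccc(OC)cc1)c1cc(Br)c(OC)c(Br)c1)c1cc(Br)c(OC)c(Br)c1 | intermediate (not isolated)
9 | rac-1,3-bis(3,5-dibromo-4-methoxyphenyl)-5-(4-methoxyphenyl)pent-4-yn-1-one | O=C(CC(C#Cc1ccc(OC)cc1)c1cc(Br)c(OC)c(Br)c1)c1cc(Br)c(OC)c(Br)c1 | intermediate
10 | 7-methyl-1,5,7-triazabicyclo[4.4.0]dec-5-enium 2-(3,5-dibromo-4-methoxybenzoyl)-3-(3,5-dibromo-4-methoxyphenyl)-5-(4-methoxyphenyl)pent-4-ynoate (diastereomer mixture, racemic) | CN1CCCN2CCC[NH+]=C12.[O-]C(=O)C(C(=O)c1cc(Br)c(OC)c(Br)c1)C(C#Cc1ccc(OC)cc1)c1cc(Br)c(OC)c(Br)c1 | intermediate (not isolated)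
11 | vinylsilver lactone: 3-(3,5-dibromo-4-methoxybenzoyl)-4-(3,5-dibromo-4-methoxyphenyl)-5-[(4-methoxyphenyl)(argentio)methylidene]oxolan-2-one, ring oxygen and silver trans across the exocyclic double bond (racemic) | O=C1O/C(=C(/[Ag])c2ccc(OC)cc2)C(c2cc(Br)c(OC)c(Br)c2)C1C(=O)c1cc(Br)c(OC)c(Br)c1 | intermediate (not isolated)
12 | rac-(3S,4S)-3-(3,5-dibromo-4-methoxybenzoyl)-4-(3,5-dibromo-4-methoxyphenyl)-5-[(Z)-(4-methoxyphenyl)methylidene]oxolan-2-one (aroyl and aryl trans; one enantiomer drawn) | O=C1O/C(=C\c2ccc(OC)cc2)[C@H](c2cc(Br)c(OC)c(Br)c2)[C@H]1C(=O)c1cc(Br)c(OC)c(Br)c1 | intermediate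
13 | rac-(3S,4S)-3-(3,5-dibromo-4-methoxybenzoyl)-4-(3,5-dibromo-4-methoxyphenyl)-5-[(Z)-(4-methoxyphenyl)methylidene]-3-(phenylselanyl)oxolan-2-one (SePh trans to the C4 aryl group and cis to H-4; one enantiomer drawn) | O=C1O/C(=C\c2ccc(OC)cc2)[C@H](c2cc(Br)c(OC)c(Br)c2)[C@]1([Se]c3ccccc3)C(=O)c1cc(Br)c(OC)c(Br)c1 | intermediate (not isolated)
14 | selenoxide of 13 (same relative configuration at C3 and C4, mixture at selenium) | O=C1O/C(=C\c2ccc(OC)cc2)[C@H](c2cc(Br)c(OC)c(Br)c2)[C@]1([Se](=O)c3ccccc3)C(=O)c1cc(Br)c(OC)c(Br)c1 | intermediate (not isolated)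
15 | (Z)-3-(3,5-dibromo-4-methoxybenzoyl)-4-(3,5-dibromo-4-methoxyphenyl)-5-[(4-methoxyphenyl)methylidene]furan-2(5H)-one (tri-O-methyl cadiolide A) | O=C1O/C(=C\c2ccc(OC)cc2)C(c2cc(Br)c(OC)c(Br)c2)=C1C(=O)c1cc(Br)c(OC)c(Br)c1 | intermediate
16 | tris(dibromoboryl) ether of cadiolide A (all three phenol oxygens as O–BBr2, Z) | O=C1O/C(=C\c2ccc(OB(Br)Br)cc2)C(c2cc(Br)c(OB(Br)Br)c(Br)c2)=C1C(=O)c1cc(Br)c(OB(Br)Br)c(Br)c1 | intermediate (not isolated)
17 | cadiolide A, (Z)-3-(3,5-dibromo-4-hydroxybenzoyl)-4-(3,5-dibromo-4-hydroxyphenyl)-5-[(4-hydroxyphenyl)methylidene]furan-2(5H)-one | O=C1O/C(=C\c2ccc(O)cc2)C(c2cc(Br)c(O)c(Br)c2)=C1C(=O)c1cc(Br)c(O)c(Br)c1 | target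

**Step count and risks**

Total step count: 6. Longest linear sequence: 6 steps (1 → 2 → 4 → 9 → 12 → 15 → 17).

Steps most likely to fail:

1. Step 4. The enol oxygen may close onto the silver-activated alkyne faster than carboxylation occurs (cycloisomerisation to a furan without CO2). Closure may drift to the 6-endo mode because the anisyl group polarises the alkyne. The β-keto carboxylate may lose CO2 again before ring closure, or the propargylic C–H may be shifted by the base to an allene. Fallback: the C–C bond and the C–O bond are made in two separate, stoichiometrically driven operations. Setting out from 9, the kinetic lithium enolate (LiN(SiMe3)2, THF, −78 °C) is quenched with dry CO2 and acidified cold to give 2-(3,5-dibromo-4-methoxybenzoyl)-3-(3,5-dibromo-4-methoxyphenyl)-5-(4-methoxyphenyl)pent-4-ynoic acid F1. This alkynoic acid is cycloisomerised at once with catalytic Ag2CO3 in MeCN at rt (5-exo-dig, anti addition), which brings the route back at 12.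

2. Step 5. PhSeCl may add to the electron-rich enol-ether double bond instead of the β-keto lactone enol. Selenenylation may occur on the face that leaves no syn β-hydrogen. The peroxide may over-oxidise the product. Fallback: the oxidation is moved to the other end of the conjugated system and run as a hydride abstraction. Setting out from 12, acid-then-base tautomerisation (camphorsulfonic acid, CH2Cl2, then Et3N) moves the exocyclic double bond into the ring to give rac-3-(3,5-dibromo-4-methoxybenzoyl)-4-(3,5-dibromo-4-methoxyphenyl)-5-(4-methoxybenzyl)furan-2(5H)-one F2. DDQ in dry dioxane at 80 °C then abstracts hydride from the p-methoxybenzylic CH2, and loss of the acidic H-5 gives the Z-benzylidene, so the route is rejoined at 15.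

3. Step 3. The alane may add 1,2 to the carbonyl, transfer an ethyl group, or react sluggishly with the hindered, Lewis-basic chalcone. Fallback: the same ketone is made by forming the C2–C3 bond through propargylic substitution instead of the C3–C4 bond through conjugate addition. Setting out from 3 and 6 (from 5 and n-BuLi, THF, −78 °C, NH4Cl quench), 1,2-addition gives rac-1-(3,5-dibromo-4-methoxyphenyl)-3-(4-methoxyphenyl)prop-2-yn-1-ol F3. Ketone 2 is converted with Me3SiOTf and Et3N in CH2Cl2 into {[1-(3,5-dibromo-4-methoxyphenyl)ethenyl]oxy}trimethylsilane F4. BF3·OEt2 in CH2Cl2 at −40 °C ionises F3 to the aryl-stabilised propargylic cation, which is captured by F4 at the propargylic carbon, and the route is rejoined at 9.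

**Further compounds**

F1 | step 4 | 2-(3,5-dibromo-4-methoxybenzoyl)-3-(3,5-dibromo-4-methoxyphenyl)-5-(4-methoxyphenyl)pent-4-ynoic acid (diastereomer mixture, racemic) | OC(=O)C(C(=O)c1cc(Br)c(OC)c(Br)c1)C(C#Cc1ccc(OC)cc1)c1cc(Br)c(OC)c(Br)c1
F2 | step 5 | rac-3-(3,5-dibromo-4-methoxybenzoyl)-4-(3,5-dibromo-4-methoxyphenyl)-5-(4-methoxybenzyl)furan-2(5H)-one | O=C1OC(Cc2ccc(OC)cc2)C(c2cc(Br)c(OC)c(Br)c2)=C1C(=O)c1cc(Br)c(OC)c(Br)c1
F3 | step 3 | rac-1-(3,5-dibromo-4-methoxyphenyl)-3-(4-methoxyphenyl)prop-2-yn-1-ol | OC(C#Cc1ccc(OC)cc1)c1cc(Br)c(OC)c(Br)c1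
F4 | step 3 | {[1-(3,5-dibromo-4-methoxyphenyl)ethenyl]oxy}trimethylsilane | C=C(O[Si](C)(C)C)c1cc(Br)c(OC)c(Br)c1
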